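## Retrosynthetic overview

- The target is the 7-O-ether of isofraxidin with a geraniol-derived side chain. The side chain carries a (2R,3R)-oxirane with CH2O and the C4' chain trans, an (E)-C5'=C6' bond and a tertiary C7' alcohol. The last disconnection is the aryl O–C1' bond (Mitsunobu); C1' is not a stereocentre.
- Side chain: Sharpless epoxidation of geraniol with D-(−)-diethyl tartrate sets both oxirane stereocentres. A singlet-oxygen ene reaction and reduction then move the C6=C7 bond to C5=C6 and install the tertiary hydroxyl.
- Coumarin: ring B (the pyranone) is closed onto ring A (the benzene ring) by forming C4–C4a through hydroarylation of an aryl propiolate. The strategy rests on C4a being the only unsubstituted ortho carbon of the 2,4-dimethoxy-3-alkoxyphenol and lying para to the C7 oxygen, so the alkyne can close at one site only.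
- The C7 oxygen is carried as a benzyl ether through the ring closure. The phenol precursor comes from 2,6-dimethoxyphenol by benzylation, formylation and Dakin oxidation.
- Ring order: ring A is bought, ring B is formed in step 5, the oxirane is formed in step 7 and attached in step 9.

Key step: step 5

## Route

Step 1
Reactants: 1 2,6-dimethoxyphenol
Product: 2 2-(benzyloxy)-1,3-dimethoxybenzene
Conditions: BnBr, K2CO3, DMF, 60 °C
Reagents that add atoms: benzyl bromide, BrCc1ccccc1
Why: Williamson etherification (SN2 of the phenoxide on benzyl bromide) should mask the future C7 oxygen with a group that tolerates the formylation, the peracid oxidation and the π-acid ring closure.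

Step 2
Reactants: 2 2-(benzyloxy)-1,3-dimethoxybenzene
Product: 4 3-(benzyloxy)-2,4-dimethoxybenzaldehyde, via aryl dimethyliminium chloride 3 (not isolated)
Conditions: POCl3, DMF, 0 → 75 °C; then aq NaOAc, rt
Reagents that add atoms: N,N-dimethylformamide, CN(C)C=O; water, O
Why: Vilsmeier–Haack formylation, in which the central benzyloxy group is twisted out of the ring plane by its two neighbours, so the chloroiminium ion should attack the carbon para to one methoxy group and ortho to the other (as 1,2,3-trimethoxybenzene does), and hydrolysis of the iminium salt gives the aldehyde.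

Step 3
Reactants: 4 3-(benzyloxy)-2,4-dimethoxybenzaldehyde
Product: 6 3-(benzyloxy)-2,4-dimethoxyphenol, via aryl formate 5 (not isolated)
Conditions: mCPBA, CH2Cl2, 0 °C → rt; aq NaHCO3 wash; then K2CO3 (cat.), MeOH, rt
Reagents that add atoms: mCPBA, OOC(=O)c1cccc(Cl)c1
Why: Dakin-type Baeyer–Villiger oxidation, in which the electron-rich aryl group migrates in the Criegee intermediate to give the aryl formate, whose methanolysis should release the phenol while benzyl and methyl ethers stay intact.

Step 4
Reactants: 6 3-(benzyloxy)-2,4-dimethoxyphenol; 7 propiolic acid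
Product: 8 3-(benzyloxy)-2,4-dimethoxyphenyl propiolate
Conditions: DCC, DMAP (cat.), CH2Cl2, −20 → 0 °C
Reagents that add atoms: none
Why: Steglich esterification through the O-acylisourea of propiolic acid, run cold so that acylation of the phenol should outrun conjugate addition to the ynoate.

Step 5
Reactants: 8 3-(benzyloxy)-2,4-dimethoxyphenyl propiolate
Product: 9 7-(benzyloxy)-6,8-dimethoxycoumarin
Conditions: [(2-biphenylyl)P(t-Bu)2]Au(NCMe)SbF6 (5 mol %), dry CH2Cl2, rt → 40 °C
Reagents that add atoms: none
Why: The cationic monovalent gold complex binds the terminal alkyne of 8, and the arene carbon ortho to the ester oxygen (the future C4a) attacks the distal alkyne carbon anti to gold; the arenium ion, stabilised by the para benzyloxy oxygen, loses a proton and protodeauration of the vinylgold species at C3 releases 9 and the catalyst. The closest known reaction type is the π-acid-catalysed (gold, platinum or palladium) intramolecular hydroarylation of aryl alkynoates to coumarins, which is established for terminal propiolates of alkoxyphenols. Ring B closes in 6-endo-dig mode by forming the C4–C4a bond, and no stereocentre is created. The step needs site selectivity on ring A and endo selectivity at the alkyne. The first is enforced because the other ortho carbon carries the C8 methoxy group; the second should follow from the unsubstituted alkyne terminus, which favours direct ortho attack over ipso attack at C8a leading to a spirocycle. The conditions are neutral, so the benzyl ether should survive, and the acid-sensitive epoxide is not yet in the molecule.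

Step 6
Reactants: 9 7-(benzyloxy)-6,8-dimethoxycoumarin
Product: 11 isofraxidin (7-hydroxy-6,8-dimethoxycoumarin), via aryl dichloroborinate 10 (not isolated)
Conditions: BCl3, C6HMe5, CH2Cl2, −78 °C; then MeOH, −78 °C → rt
Reagents that add atoms: none
Why: Lewis-acid debenzylation with pentamethylbenzene as a non-basic benzyl-cation scavenger should cleave only the benzyl aryl ether at −78 °C, leaving the methyl ethers, the lactone and the C3=C4 bond (which hydrogenolysis could reduce) untouched.

Step 7
Reactants: 12 geraniol
Product: 13 (2R,3R)-2,3-epoxygeraniol, [(2R,3R)-3-methyl-3-(4-methylpent-3-en-1-yl)oxiran-2-yl]methanol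
Conditions: Ti(OiPr)4 (5 mol %), D-(−)-diethyl tartrate (6 mol %), t-BuOOH, 4 Å MS, CH2Cl2, −20 °C
Reagents that add atoms: tert-butyl hydroperoxide, CC(C)(C)OO
Why: Sharpless asymmetric epoxidation, in which the titanium tartrate complex binds the allylic alcohol and delivers oxygen to one face of C2=C3 only; the D-(−)-tartrate should give the (2R,3R)-epoxide, the (E)-alkene fixes the trans relation of CH2OH and the chain, and the isolated C6=C7 bond does not react.

Step 8
Reactants: 13 (2R,3R)-2,3-epoxygeraniol
Product: 15 (E)-5-[(2R,3R)-3-(hydroxymethyl)-2-methyloxiran-2-yl]-2-methylpent-3-en-2-ol, via tertiary allylic hydroperoxide 14 (not isolated)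
Conditions: O2, hν (visible), tetraphenylporphyrin (cat.), CH2Cl2, 0 °C; then PPh3, 0 °C → rt; chromatography
Reagents that add atoms: oxygen, O=O
Why: Schenck ene reaction of singlet oxygen at the trisubstituted C6=C7 bond followed by phosphine reduction of the O–O bond, in which hydrogen abstraction from C5 gives the tertiary hydroperoxide with an (E)-C5=C6 bond; abstraction from a methyl group is expected to give a comparable amount of a secondary regioisomer that chromatography should remove, and the oxirane stereocentres are not involved.

Step 9
Reactants: 11 isofraxidin; 15 (E)-5-[(2R,3R)-3-(hydroxymethyl)-2-methyloxiran-2-yl]-2-methylpent-3-en-2-ol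
Product: 16 7-{[(2R,3R)-3-((E)-4-hydroxy-4-methylpent-2-en-1-yl)-3-methyloxiran-2-yl]methoxy}-6,8-dimethoxy-2H-chromen-2-one (target)
Conditions: PPh3, DIAD, THF, 0 °C → rt
Reagents that add atoms: none
Why: Mitsunobu etherification, in which the primary alcohol is activated as its alkoxyphosphonium ion and displaced by the acidic phenoxide at a non-stereogenic CH2; the tertiary alcohol is inert and the neutral conditions should preserve the epoxide, so both stereocentres of 15 pass unchanged into 16.

## Compound list

1 | 2,6-dimethoxyphenol | COc1cccc(OC)c1O | starting material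
2 | 2-(benzyloxy)-1,3-dimethoxybenzene | COc1cccc(OC)c1OCc1ccccc1 | intermediate
3 | [3-(benzyloxy)-2,4-dimethoxybenzylidene]dimethyliminium chloride | C[N+](C)=Cc1ccc(OC)c(OCc2ccccc2)c1OC.[Cl-] | intermediate
4 | 3-(benzyloxy)-2,4-dimethoxybenzaldehyde | O=Cc1ccc(OC)c(OCc2ccccc2)c1OC | intermediate
5 | 3-(benzyloxy)-2,4-dimethoxyphenyl formate | O=COc1ccc(OC)c(OCc2ccccc2)c1OC | intermediate
6 | 3-(benzyloxy)-2,4-dimethoxyphenol | Oc1ccc(OC)c(OCc2ccccc2)c1OC | intermediate
7 | propiolic acid | C#CC(=O)O | starting material
8 | 3-(benzyloxy)-2,4-dimethoxyphenyl propiolate | C#CC(=O)Oc1ccc(OC)c(OCc2ccccc2)c1OC | intermediate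
9 | 7-(benzyloxy)-6,8-dimethoxycoumarin | COc1cc2ccc(=O)oc2c(OC)c1OCc1ccccc1 | intermediate
10 | 7-(dichloroboryloxy)-6,8-dimethoxycoumarin | COc1cc2ccc(=O)oc2c(OC)c1OB(Cl)Cl | intermediate
11 | isofraxidin (7-hydroxy-6,8-dimethoxycoumarin) | COc1cc2ccc(=O)oc2c(OC)c1O | intermediate
12 | geraniol | CC(C)=CCC/C(C)=C/CO | starting material
13 | (2R,3R)-2,3-epoxygeraniol | OC[C@H]1O[C@]1(C)CCC=C(C)C | intermediate
14 | {(2R,3R)-3-[(E)-4-hydroperoxy-4-methylpent-2-en-1-yl]-3-methyloxiran-2-yl}methanol | OC[C@H]1O[C@]1(C)C/C=C/C(C)(C)OO | intermediate
15 | (E)-5-[(2R,3R)-3-(hydroxymethyl)-2-methyloxiran-2-yl]-2-methylpent-3-en-2-ol | OC[C@H]1O[C@]1(C)C/C=C/C(C)(C)O | intermediate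
16 | 7-{[(2R,3R)-3-((E)-4-hydroxy-4-methylpent-2-en-1-yl)-3-methyloxiran-2-yl]methoxy}-6,8-dimethoxy-2H-chromen-2-one | COc1cc2ccc(=O)oc2c(OC)c1OC[C@H]1O[C@]1(C)C/C=C/C(C)(C)O | target

## Summary and risks

Total step count: 9. Longest linear sequence: 7 steps (steps 1–6, then step 9). The side chain takes 2 steps (7 and 8) before the coupling.

**Step 5 (key ring closure).** The cyclisation may be slow because the twisted C7 benzyloxy group donates only weakly to C4a. The catalyst may also be lost through gold acetylide formation at the terminal alkyne, or ipso attack with rearrangement may compete. The fallback builds the C4–C4a bond by formylation and sets out from phenol 6. Magnesium-mediated ortho-formylation (MgCl2, Et3N, paraformaldehyde, MeCN, reflux) at the only free ortho carbon should give 4-(benzyloxy)-2-hydroxy-3,5-dimethoxybenzaldehyde F1. Heating F1 with ethyl (triphenylphosphoranylidene)acetate in N,N-diethylaniline at reflux should give ethyl (E)-3-[4-(benzyloxy)-2-hydroxy-3,5-dimethoxyphenyl]prop-2-enoate F2, which isomerises and lactonises in the same flask. The fallback returns to the route at coumarin 9.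

**Step 8 (ene reaction).** Hydrogen abstraction from the methyl group competes with abstraction from C5, which lowers throughput and makes the separation demanding. The fallback is regiospecific and sets out from geraniol 12. Acetylation (Ac2O, pyridine) gives geranyl acetate F3. One equivalent of mCPBA in CH2Cl2 at 0 °C should epoxidise the more electron-rich distal alkene to give 6,7-epoxygeranyl acetate F4. Phenylselenide (PhSeSePh, NaBH4, EtOH) should open F4 at the secondary carbon to give the hydroxy selenide F5. Oxidation with H2O2 in THF triggers selenoxide syn-elimination, which can only go toward C5 because C7 has no hydrogen, and should give (2E,5E)-7-hydroxy-3,7-dimethylocta-2,5-dien-1-yl acetate F6. Methanolysis (K2CO3, MeOH) gives (2E,5E)-3,7-dimethylocta-2,5-diene-1,7-diol F7. Sharpless epoxidation of F7 under the conditions of step 7 should act on the primary allylic alcohol far faster than on the tertiary one. The fallback returns to the route at epoxy diol 15.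

**Step 9 (Mitsunobu coupling).** The phenoxide is flanked by two methoxy groups and may substitute slowly, and the epoxide may be opened or the activated alcohol may decompose. The fallback is a two-stage Williamson etherification and sets out from epoxy diol 15. Selective sulfonylation of the primary hydroxyl (TsCl, Et3N, DMAP cat., CH2Cl2, 0 °C) should give [(2R,3R)-3-((E)-4-hydroxy-4-methylpent-2-en-1-yl)-3-methyloxiran-2-yl]methyl 4-toluenesulfonate F8. F8 would then be displaced at CH2 by the caesium salt of isofraxidin 11 (Cs2CO3, DMF, rt). The fallback returns to the route at target 16.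

## Further compounds

F1 | step 5 | 4-(benzyloxy)-2-hydroxy-3,5-dimethoxybenzaldehyde | O=Cc1cc(OC)c(OCc2ccccc2)c(OC)c1O
F2 | step 5 | ethyl (E)-3-[4-(benzyloxy)-2-hydroxy-3,5-dimethoxyphenyl]prop-2-enoate | CCOC(=O)/C=C/c1cc(OC)c(OCc2ccccc2)c(OC)c1O
F3 | step 8 | geranyl acetate | CC(C)=CCC/C(C)=C/COC(C)=O
F4 | step 8 | 6,7-epoxygeranyl acetate (racemic at C6) | CC(=O)OC/C=C(\C)CCC1OC1(C)C
F5 | step 8 | (E)-7-hydroxy-3,7-dimethyl-6-(phenylselanyl)oct-2-en-1-yl acetate | CC(=O)OC/C=C(\C)CCC([Se]c1ccccc1)C(C)(C)O
F6 | step 8 | (2E,5E)-7-hydroxy-3,7-dimethylocta-2,5-dien-1-yl acetate | CC(=O)OC/C=C(\C)C/C=C/C(C)(C)O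
F7 | step 8 | (2E,5E)-3,7-dimethylocta-2,5-diene-1,7-diol | OC/C=C(\C)C/C=C/C(C)(C)O
F8 | step 9 | [(2R,3R)-3-((E)-4-hydroxy-4-methylpent-2-en-1-yl)-3-methyloxiran-2-yl]methyl 4-toluenesulfonate | Cc1ccc(cc1)S(=O)(=O)OC[C@H]1O[C@]1(C)C/C=C/C(C)(C)O
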